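What is left of the free monomer is the small number worth reckoning in these flasks, and the monomer in chains is then the charge minus it: in the grey run the two readings at 1.33 min add to 102%, with a scatter of 1 percentage point on each.

| flask | free monomer | initiator | remark | time |
|---|---|---|---|---|
| grey | 0.093 M | 5 mol% | run made earlier |  |
| green | 0.093 M | 7.5 mol% | run made earlier |  |
| ochre | 0.19 M | 10 mol% | run made earlier |  |
| flask | 0.093 M | 10 mol% |  | 15 min |

| run | time / min | monomer in chains / % | free monomer / % |
|---|---|---|---|
| grey | 1.33 | 66.9 | 34.9 |
| grey | 3.00 | 90.9 | 8.6 |
| grey | 8.00 | 100.3 | 1.1 |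
| grey | 20.0 | 99.2 | 0.9 |
| green | 1.33 | 80.8 | 21.1 |
| green | 3.00 | 97.2 | 2.0 |
| green | 8.00 | 100.5 | 0.8 |
| green | 20.0 | 100.1 | 0 |
| ochre | 5.00 | 100.6 | 0 |
| ochre | 10.0 | 100.8 | 0 |
| ochre | 15.0 | 101.5 | 0.2 |
| ochre | 20.0 | 99.8 | 0.2 |

(readings scatter by 1 percentage point)

- the analysis behind the earlier runs scatters by 1 percentage point, standard deviation
- a reading or a percentage of monomer in chains counts all its forms, free or not

1. amount of monomer in chains in percent of the free monomer charged, at 50 s, 4.0 min and 15 min

The first readings of the grey and green runs, taken as ln(charge/c free monomer) divided by loading and time, give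

grey: 15.8 min⁻¹; green: 15.6 min⁻¹

Their mean, 15.7 min⁻¹, is the leftover constant, a pseudo-first-order constant per unit of loading, read at 0.093 M, the concentration this flask shares with both runs. For this flask it gives

leftover at 50 s = 1/exp(s · loading · time) = 27.0%, so 73.0% in chains

leftover at 4.0 min = 0.186%, so 99.8% in chains

But 50 s lies before any reading, and a delayed start would leave more. The grey slope between its first two readings, 0.839 min⁻¹, runs back to a delay of 0.0749 min, shorter than 50 s, so the estimate stands. The loading of 10 mol% is a further doubt, and it remains: the ochre run has that loading but at 0.19 M, and its 0% free monomer at 5.00 min yields no constant. The ochre chains read 99.8% to 101.5% over its readings, and for this flask at 15 min the leftover constant reckons >99.9% in chains.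

The forecast, reckoned apart from this, says 74%, 99.8% and 100%, holding that “the rate is first order in initiator”; at 50 s it stands above the reckoning here.

The flask gives 74.8%, 99.8% and 100%.

    free monomer + initiator → living end + monomer in chains (k = 10.0 M⁻¹ s⁻¹)
    free monomer + living end → monomer in chains + living end, rate k2*[living end]*[free monomer] (k = 2.80 M⁻¹ s⁻¹)
    crystals ⇌ monomer in chains, rate k3*(cs3 - [monomer in chains]) while solid is left; crystals form when [monomer in chains] > cs3 (solubility = 0.0650 M, k = 0.190 s⁻¹)

In this flask at 15.0 min, crystals make 30.1% of the free monomer charged, and they are counted in the monomer in chains. The leftover constant gives 9.49% for this flask at 1.50 min, where it holds 8.89% free monomer. The grey run at 3.00 min has the same product of loading and time, so 9.47% is reckoned for it, and its reading was 8.6%.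

(The data are simulated with constants of no real substance; noise was put on by code.)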